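## Compound numbers used throughout

1 silyloxy enone (bought) · 2 iodo enone · 3 Me4Sn · 4 methyl enone · 5 allylmagnesium bromide · 6 silyl enol ether · 7 methacrolein · 8 aldol · 9 diol · 10 acetonide · 11 C9 alcohol · 12 C9 ketone · 13 isopropylmagnesium chloride · 14 tertiary carbinol · 15 triol · 16 bicyclic triol · 17 enone diol · 18 bis(triethylsilyl) enone · 19 potassium dienolate · 20 deconjugated ketone · 21 epoxy ketone · 22 1β-hydroxy enone · 23 4-methoxybenzoyl chloride · 24 bis-silyl anisoate · 25 anisoate diol · 26 acetic anhydride · 27 acetate · 28 saturated hydrindanone · 29 silyl enol ether (precursor of the key step) · 30 diiodomethane · 31 siloxycyclopropane · 32 β-chloro ketone · 33 ring-enlarged enone · 34 allylic alcohol · 35 target.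

## Analysis of the target

Target 35 is a trans-fused bicyclo[5.3.0]decane, a hydroazulene of the daucane type. With the locants used throughout, the seven-membered ring is C1 (anisoyloxy), C2 (CH2), C3 (methyl-bearing alkene carbon), C4 (alkene CH), C5 (free carbinol), C6 (quaternary, methyl) and C10 (ring-fusion CH), and the five-membered ring is C6, C7 (acetoxy), C8 (CH2), C9 (tertiary carbinol with isopropyl) and C10. Calling the face of H-10 β and the face of the C6 methyl α, the six stereocentres are 6α-methyl, 10β-H (trans fusion), 1β-anisoyloxy, 5α-hydroxy, 7β-acetoxy and 9α-hydroxy/9β-isopropyl. The quaternary carbon C6 therefore lies between two oxygenated carbons (C5 and C7) and C10 between C9 and C1, so that all six centres sit on a contiguous belt around the ring fusion. Sensitive points are the two different esters beside a free allylic and a free tertiary alcohol (acyl migration, solvolysis), and the 1,3-dioxygenation C7/C9, which eliminates or fragments by retro-aldol whenever one of the two carbons is a ketone. What makes the synthesis hard is the seven-membered ring with its trisubstituted alkene, the trans fusion at a quaternary carbon, and the need to tell four oxygen functions apart. The strategy rests on the array C5(O)–C4H=C3(CH3) next to quaternary C6: without C4 it is a six-membered 2-methyl ketone (C5 carbonyl, C3 α-carbon) in a trans-hydrindane, which can enolise only toward C3, so one carbon can be inserted between C5 and C3 without a regiochemical choice.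

## Retrosynthetic reasoning

**35 to 33.** The tertiary C9 hydroxyl is uncovered last from silyl ether 34, and the C5 carbinol is traced back (C5–H bond) to ketone 33. The allylic alcohol then never needs a protecting group. Both esters are in place before it exists, and its configuration is decided by the C6 methyl that flanks the carbonyl.

**33 to 29.** C4 is removed: the bonds C4–C5 and C3–C4 are cut and C3–C5 is restored, which leads to silyl enol ether 29 of a trans-hydrindanone and the one-carbon donor 30. This is preferred to a direct seven-ring closure because a six-membered ring forms easily and the insertion creates no stereocentre. The forward reaction has to add a carbenoid to the C3=C5 enol ether and then break the internal bond of the cyclopropane.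

**29 to 27.** The enol ether is traced to ketone 28 and this, by removal of the hydrogens at C2 and C3, to enone 27. The C2=C3 double bond is kept this long because it is the handle that brings oxygen to C1 and that closes the ring.

**27 to 22.** The two ester C–O bonds are cut in an order that makes each acylation unambiguous. The anisoate from 23 goes on when C1–OH is the only free hydroxyl (22). The acetate from 26 goes on when only the secondary C7–OH and the unreactive tertiary C9–OH are free (25).

**22 to 17.** The C1–O bond is traced to a β,γ-epoxy ketone 21, this to the C1=C2 alkene 20, and 20 to the conjugated enone 18 by moving the double bond. C1 is γ to the C5 carbonyl, so the oxygen can be delivered through the alkene on a rigid trans-fused ring, where the axial C6 methyl decides the face. Reduction of a C1 ketone would be expected to give the wrong, axial alcohol for the same steric reason.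

**17 to 15.** The C2=C3 bond is cut (ring-closing metathesis of diene 15). C5 is kept at the allylic alcohol level until after ring closure, because an allylic carbinol can be oxidised in the presence of the C7 carbinol.

**15 to 9.** The C9–isopropyl bond is cut to ketone 12 and nucleophile 13. This addition is placed where the molecule holds no ester and no other carbonyl, and where the adjacent allyl group on C10 controls the face. Ketone 12 comes from silyl ether 10 by deprotection and oxidation. The acetonide of 10 masks the C5 and C7 oxygens of diol 9 in one operation.

**9 to 4.** Diol 9 comes from ketone 8 (C7–H bond). The C5–C6 bond of 8 is cut to silyl enol ether 6 and aldehyde 7, and the C1–C10 bond of 6 to enone 4 and allyl nucleophile 5. These two bonds are formed trans to each other on the cyclopentane, first anti to the C9 silyl ether and then anti to the new allyl group, and this is the trans ring fusion.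

**4 to 1.** The C6–methyl bond is cut to iodo enone 2 and methyl donor 3. Enone 1 is commercially available as the single enantiomer and supplies the only stereocentre that is bought.

## Alternatives that were turned down

**Alternative 1:** The bonds C6–C10 and C1–C2 are cut at once, which leaves an open chain: a 1-siloxyvinylcyclopropane (C2 to C6) tethered through C7–C9 to an ethoxyalkyne (C10, C1). In the forward direction [Rh(CO)2Cl]2 would open the cyclopropane, insert the alkyne and eliminate reductively, a (5+2) cycloaddition that closes both rings and gives bis(enol ether) A1.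
- For it: both rings form in one step, the oxygens at C1 and C5 arrive as enol ethers in the right places, and the C4=C5 silyl enol ether could be dehydrogenated directly to the C3=C4 enone. In convergence it is clearly stronger than the chosen route.
- Against it: the alkene partner is fully substituted at the carbon that becomes quaternary C6 and is electron-rich, and the ynol ether is a fragile partner for the metal.
- Against it: C10 is sp2 in A1. The trans ring fusion, C1 and C5 would all have to be set afterwards on a flexible hydroazulene, where protonation at C10 next to a C1 ketone is not expected to favour the trans isomer.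
- Against it: the open chain must already carry C7 and the tertiary C9 carbinol, both made without a ring to guide them.
- Comparison: the chosen route is longer, but it sets the C6/C10 relationship by anti addition and anti trapping on a cyclopentenone, and places C1 on a rigid six-membered ring.

**Alternative 2:** The C8–C9 bond is cut. Rh2(OAc)4 would decompose a diazoketone, and the carbenoid carbon C8 would insert into the ether-activated tertiary C9–H five atoms away with retention, closing the cyclopentanone A2.
- For it: a secondary carbinol stereocentre, easy to make, is turned into the tertiary C9 centre without any organometallic addition. On this point it is stronger than the chosen route, which needs deprotection, oxidation and a face-selective addition for C9.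
- Against it: only the five-membered ring is made. In A2 the carbons C1 and C5 are an ester and an acyloxymethyl group, and C2, C3, C4, the methyl group, the seven-membered ring and the configurations at C1, C5 and C7 are all still to come.
- Against it: the vicinal C6/C10 centres must be built on an open chain, and insertion at a crowded silyloxy-isopropyl carbon competes with attack on the silyl groups and with hydride shift.
- Comparison: the chosen strategy has a fixed, low-risk answer for the seven-membered ring, the part that alternative 2 leaves open.

**Alternative 3:** The bonds C6–CH3 and C10–C1 are cut on a cyclopentenone whose carbonyl is C9 and whose silyl ether is C7. Me2CuLi would add methyl to C6 anti to the C7 silyl ether, and the enolate, after exchange with ZnCl2, would attack an aldehyde through C10 to give aldol A3.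
- For it: C7 comes from the chiral enone with the right configuration, C9 is already a ketone ready for the isopropyl group, and the whole carbon set of the seven-membered ring is in place after one flask. It is the shortest of the four plans and handles C7 and C9 better than the chosen route.
- Against it: the cuprate must form a quaternary centre at a fully substituted β-carbon. The aldehyde needed is a β,γ-unsaturated vinyl iodide that isomerises easily, and the configuration at C1 depends on an aldol transition state that is hard to predict for a hindered cyclic enolate.
- Against it: the seven-membered ring must then be closed directly onto a neopentyl aldehyde (for example with CrCl2 and NiCl2), with C5 formed in the cyclisation and no clear control element. The anisoate must also be placed while C5–OH or C7–OH are present.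
- Comparison: the chosen strategy gives up step economy. In return it closes a six-membered ring, sets C1 on a rigid ring, sets C5 by hydride addition to a defined ketone, and acylates each hydroxyl when no other can compete.

Key step: step 20

## Route

Remark: locants C1–C10 are those of the target and β is the face of H-10. The C5 carbinol of 8–16 and C3 of 20, 21, 28 and 32 are epimer mixtures that are erased later, so these centres are left open in the SMILES.

Step 1
Reactants: 1 (R)-4-(tert-butyldimethylsilyloxy)cyclopent-2-en-1-one
Product: 2 (R)-4-(tert-butyldimethylsilyloxy)-2-iodocyclopent-2-en-1-one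
Conditions: I2, pyridine, CH2Cl2, 0 to 23 °C
Reagents that add atoms: iodine, II
Why: α-Iodination of an enone by conjugate addition of pyridine, iodination of the enolate and elimination; the silyloxy stereocentre (future C9) is not touched.

Step 2
Reactants: 2 (R)-4-(tert-butyldimethylsilyloxy)-2-iodocyclopent-2-en-1-one; 3 tetramethylstannane
Product: 4 (R)-4-(tert-butyldimethylsilyloxy)-2-methylcyclopent-2-en-1-one
Conditions: Pd2(dba)3 (cat.), AsPh3, CuI, NMP, 60 °C
Reagents that add atoms: none
Why: Stille coupling of an α-iodo enone; the neutral conditions avoid β-elimination of the silyloxy group, and the methyl group is the future C6 methyl.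

Step 3
Reactants: 4 (R)-4-(tert-butyldimethylsilyloxy)-2-methylcyclopent-2-en-1-one; 5 allylmagnesium bromide
Product: 6 (3R,4R)-3-allyl-4-(tert-butyldimethylsilyloxy)-2-methyl-1-(trimethylsilyloxy)cyclopent-1-ene
Conditions: CuBr·SMe2 (cat.), Me3SiCl, THF, −78 °C; Et3N
Reagents that add atoms: chlorotrimethylsilane, C[Si](C)(C)Cl
Why: Copper-catalysed conjugate addition of the allyl Grignard reagent, accelerated by the silyl chloride; the allyl group should enter C10 anti to the C9 silyl ether, as is usual for 4-silyloxycyclopentenones, and the enolate is trapped as the regiodefined silyl enol ether.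

Step 4
Reactants: 6 silyl enol ether; 7 methacrolein (2-methylprop-2-enal)
Product: 8 (2S,3R,4R)-3-allyl-4-(tert-butyldimethylsilyloxy)-2-(1-hydroxy-2-methylprop-2-en-1-yl)-2-methylcyclopentan-1-one (both carbinol epimers)
Conditions: TiCl4, CH2Cl2, −78 °C
Reagents that add atoms: none
Why: Mukaiyama aldol addition; the activated aldehyde should attack C6 on the face opposite the neighbouring allyl group, which sets the quaternary centre with C5 trans to C1 (the later trans ring fusion); the C5 carbinol mixture is erased in step 12.

Step 5
Reactants: 8 aldol
Product: 9 (1S,2R,3R,4R)-3-allyl-4-(tert-butyldimethylsilyloxy)-2-(1-hydroxy-2-methylprop-2-en-1-yl)-2-methylcyclopentan-1-ol (7β-alcohol)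
Conditions: LiBH(s-Bu)3, THF, −78 to −20 °C; then NaOH, H2O2
Reagents that add atoms: none
Why: Sterically controlled ketone reduction; the β face of C7 is screened by the branched C5 side chain on C6 and by the C9 silyl ether, so the bulky hydride should attack from the α face (past the small C6 methyl) and give the 7β-alcohol, cis to the C9 oxygen as in reductions of E-type prostaglandin intermediates.

Step 6
Reactants: 9 diol
Product: 10 acetonide (2,2-dimethyl-1,3-dioxane across the C5 and C7 oxygens; 9β-silyloxy, 10α-allyl, 6α-methyl)
Conditions: Me2C(OMe)2, PPTS, CH2Cl2, 23 °C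
Reagents that add atoms: 2,2-dimethoxypropane, COC(C)(C)OC
Why: Acetal formation of the 1,3-diol whose two oxygens lie on the same face of the cyclopentane; both hydroxyls are masked in one operation and the secondary silyl ether survives the weak acid.

Step 7
Reactants: 10 acetonide
Product: 11 C9 alcohol (9β-OH)
Conditions: Bu4NF, THF, 23 °C
Reagents that add atoms: none
Why: Fluoride cleavage of the silyl ether; the acetonide and both alkenes are inert.

Step 8
Reactants: 11 C9 alcohol
Product: 12 C9 ketone
Conditions: Pr4NRuO4 (cat.), N-methylmorpholine N-oxide, 4 Å molecular sieves, CH2Cl2, 23 °C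
Reagents that add atoms: none
Why: Perruthenate-catalysed (Ley–Griffith) oxidation of a secondary alcohol under neutral conditions; no ester or second carbonyl is present, so the ketone has no β-leaving group that could eliminate.

Step 9
Reactants: 12 C9 ketone; 13 isopropylmagnesium chloride
Product: 14 tertiary carbinol (9α-OH, 9β-isopropyl; acetonide retained)
Conditions: CeCl3, THF, −78 to 0 °C
Reagents that add atoms: none
Why: 1,2-Addition of the organocerium reagent, which suppresses enolisation and β-hydride reduction; the nucleophile should approach C9 anti to the adjacent 10α-allyl group, placing isopropyl β and hydroxyl α as in the target.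

Step 10
Reactants: 14 tertiary carbinol
Product: 15 triol (free C5 allylic carbinol, 7β-OH, 9α-OH)
Conditions: AcOH–H2O–THF (3:1:1), 40 °C
Reagents that add atoms: none
Why: Acid hydrolysis of the acetonide under conditions too mild to ionise the tertiary or the allylic alcohol.

Step 11
Reactants: 15 triol
Product: 16 trans-fused bicyclic triol (C2=C3 alkene, C5 carbinol epimers, 7β-OH, 9α-OH, 9β-isopropyl, 6α-methyl, 10β-H)
Conditions: second-generation Grubbs catalyst (5 mol %), CH2Cl2, 40 °C
Reagents that add atoms: none
Why: Ring-closing metathesis between the allyl group and the 1,1-disubstituted alkene closes the cyclohexene with loss of ethene; the two tethers are trans on the cyclopentane, so the ring fusion is trans.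

Step 12
Reactants: 16 bicyclic triol
Product: 17 enone diol (C5 ketone conjugated with C2=C3)
Conditions: MnO2 (excess), CH2Cl2, 23 °C
Reagents that add atoms: none
Why: MnO2 oxidises only the allylic C5 alcohol; the C7 carbinol and the tertiary C9 alcohol are left, and the two C5 epimers converge to one enone.

Step 13
Reactants: 17 enone diol
Product: 18 7,9-bis(triethylsilyl) ether of 17
Conditions: Et3SiOTf, 2,6-lutidine, CH2Cl2, −78 to 0 °C
Reagents that add atoms: triethylsilyl trifluoromethanesulfonate, CC[Si](CC)(CC)OS(=O)(=O)C(F)(F)F
Why: Silylation of the secondary and the tertiary hydroxyl; it removes acidic protons before the strong base of step 14, a hydroxyl that could steer the oxidant in step 15, and a competing acylation site in step 16.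

Step 14
Reactants: 18 bis(triethylsilyl) enone
Product: 20 β,γ-unsaturated ketone (C1=C2), via potassium dienolate 19 (not isolated)
Conditions: KOt-Bu, t-BuOH–THF, 23 °C; added to cold 10% aq. AcOH
Reagents that add atoms: none
Why: Deconjugation of an enone: only the γ-hydrogen at C1 can be removed because C6 is quaternary, and kinetic protonation of the dienolate at the α-carbon C3 gives the β,γ-isomer; the C3 configuration is irrelevant and 20 is used crude.

Step 15
Reactants: 20 β,γ-unsaturated ketone
Product: 22 1β-hydroxy enone, via 1β,2β-epoxy ketone 21 (not isolated)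
Conditions: dimethyldioxirane, acetone–CH2Cl2, −20 to 0 °C; then DBU (cat.), 0 to 23 °C
Reagents that add atoms: dimethyldioxirane, CC1(C)OO1
Why: Epoxidation of the isolated cis alkene under steric control: the axial C6 methyl on the homoallylic carbon screens the α face, as the angular methyl does in the α-epoxidation of 5α-steroid 2-enes, so oxygen should add from the β face; DBU then opens the β,γ-epoxy ketone by E1cB through C3 and gives the γ-hydroxy enone with the C1 configuration retained.

Step 16
Reactants: 22 1β-hydroxy enone; 23 4-methoxybenzoyl chloride
Product: 25 anisoate diol (1β-anisoyloxy enone with 7β-OH and 9α-OH), via bis(triethylsilyl) anisoate 24 (not isolated)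
Conditions: pyridine, DMAP (cat.), CH2Cl2, 0 to 23 °C; then HF·pyridine, THF, 0 to 23 °C
Reagents that add atoms: none
Why: DMAP-catalysed acylation of the only free hydroxyl, then fluoride cleavage of both silyl ethers in the same flask; the ester and the enone are stable to HF·pyridine.

Step 17
Reactants: 25 anisoate diol; 26 acetic anhydride
Product: 27 7β-acetate (9α-OH free)
Conditions: pyridine, DMAP (cat.), CH2Cl2, 0 to 23 °C
Reagents that add atoms: none
Why: Acetylation of the secondary C7 alcohol; the hindered tertiary C9 alcohol should not be acylated under these conditions.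

Step 18
Reactants: 27 acetate (enone)
Product: 28 saturated trans-hydrindanone (C5 ketone, C3 methyl epimers)
Conditions: [(Ph3P)CuH]6, benzene, H2O (2 equiv), 23 °C
Reagents that add atoms: none
Why: Conjugate reduction by copper hydride: hydride adds to C2 and the copper enolate is protonated at C3; esters and the allylic C–O bond are not attacked, and the C3 epimers are of no consequence.

Step 19
Reactants: 28 saturated hydrindanone
Product: 29 trimethylsilyl enol ether (C3=C5) with 9-trimethylsilyl ether
Conditions: Me3SiOTf, Et3N, CH2Cl2, 0 to 23 °C
Reagents that add atoms: trimethylsilyl trifluoromethanesulfonate, C[Si](C)(C)OS(=O)(=O)C(F)(F)F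
Why: Soft enolisation: the ketone can enolise only toward C3, so the tetrasubstituted enol ether is the only regioisomer, and the tertiary C9 hydroxyl is silylated at the same time.

Step 20
Reactants: 29 silyl enol ether; 30 diiodomethane
Product: 33 ring-enlarged enone (hydroazulenone with C5 ketone and C3=C4), via siloxycyclopropane 31 (not isolated), via β-chloro ketone 32 (not isolated)
Conditions: Et2Zn, CH2Cl2, 0 to 23 °C; then FeCl3, DMF, 0 to 23 °C; then NaOAc, MeOH, 50 °C
Reagents that add atoms: none
Why: The zinc carbenoid EtZnCH2I adds to the electron-rich enol ether C3=C5 (Simmons–Smith reaction in the Furukawa variant), probably from the β face away from the axial C6 methyl, and gives 31, in which the new carbon C4 is bonded to C3 and C5. FeCl3 oxidises the siloxycyclopropane by one electron with loss of the silyl group to an oxygen radical at C5, whose β-scission breaks the internal C3–C5 bond, so the carbonyl forms at C5 and the tertiary radical at C3 takes chlorine from a second FeCl3 to give 32. NaOAc then removes HCl through the C4 enolate (E1cB) and places the double bond between C3 and C4 in conjugation. The closest known reaction type is the enlargement of cyclic silyl enol ethers to 2-cycloalkenones by cyclopropanation and FeCl3 opening (Saegusa ring expansion). The seven-membered ring is not closed by cyclisation but arises when the shared bond of the bicyclo[4.1.0] unit fragments. No stereocentre is formed in 33, since the two cyclopropane centres of 31 and the chlorine-bearing C3 of 32 are transient. The step needs enol ether formation toward C3, secured by quaternary C6, and cleavage of the internal rather than the external cyclopropane bond, secured by release of ring strain and by the tertiary radical at C3 as against a primary one at C4. The esters and the tertiary silyl ether should be inert to the carbenoid and, in DMF, to FeCl3.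

Step 21
Reactants: 33 ring-enlarged enone
Product: 34 5α-allylic alcohol (9-trimethylsilyl ether of the target)
Conditions: NaBH4, CeCl3·7H2O, MeOH, −40 °C
Reagents that add atoms: none
Why: Luche 1,2-reduction; the hydride should reach the C5 carbonyl from the β face, opposite the C6 methyl that flanks it, giving the 5α-alcohol, while CeCl3 suppresses conjugate reduction.

Step 22
Reactants: 34 allylic alcohol
Product: 35 target (1β-anisoyloxy, 5α-hydroxy, 7β-acetoxy, 9α-hydroxy-9β-isopropyl, 3,6α-dimethyl, 10β-H bicyclo[5.3.0]dec-3-ene)
Conditions: PPTS, MeOH, 23 °C
Reagents that add atoms: none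
Why: Acid-catalysed methanolysis of the tertiary trimethylsilyl ether; the esters and the allylic alcohol are stable to this weak acid.

## Compound list

1 | (R)-4-(tert-butyldimethylsilyloxy)cyclopent-2-en-1-one | O=C1C=C[C@H](O[Si](C)(C)C(C)(C)C)C1 | starting material
2 | (R)-4-(tert-butyldimethylsilyloxy)-2-iodocyclopent-2-en-1-one | O=C1C(I)=C[C@H](O[Si](C)(C)C(C)(C)C)C1 | intermediate
3 | tetramethylstannane | C[Sn](C)(C)C | starting material
4 | (R)-4-(tert-butyldimethylsilyloxy)-2-methylcyclopent-2-en-1-one | O=C1C(C)=C[C@H](O[Si](C)(C)C(C)(C)C)C1 | intermediate
5 | allylmagnesium bromide | C=CC[Mg]Br | starting material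
6 | (3R,4R)-3-allyl-4-(tert-butyldimethylsilyloxy)-2-methyl-1-(trimethylsilyloxy)cyclopent-1-ene | CC1=C(O[Si](C)(C)C)C[C@@H](O[Si](C)(C)C(C)(C)C)[C@@H]1CC=C | intermediate
7 | methacrolein (2-methylprop-2-enal) | C=C(C)C=O | starting material
8 | (2S,3R,4R)-3-allyl-4-(tert-butyldimethylsilyloxy)-2-(1-hydroxy-2-methylprop-2-en-1-yl)-2-methylcyclopentan-1-one, carbinol epimers | C=C(C)C(O)[C@@]1(C)C(=O)C[C@@H](O[Si](C)(C)C(C)(C)C)[C@@H]1CC=C | intermediate
9 | (1S,2R,3R,4R)-3-allyl-4-(tert-butyldimethylsilyloxy)-2-(1-hydroxy-2-methylprop-2-en-1-yl)-2-methylcyclopentan-1-ol | C=C(C)C(O)[C@@]1(C)[C@@H](O)C[C@@H](O[Si](C)(C)C(C)(C)C)[C@@H]1CC=C | intermediate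
10 | acetonide of 9 across the C5 and C7 oxygens (9β-silyloxy, 10α-allyl, 6α-methyl) | C=C(C)C1OC(C)(C)O[C@H]2C[C@@H](O[Si](C)(C)C(C)(C)C)[C@H](CC=C)[C@@]12C | intermediate
11 | 9β-alcohol from 10 | C=C(C)C1OC(C)(C)O[C@H]2C[C@@H](O)[C@H](CC=C)[C@@]12C | intermediate
12 | C9 ketone from 11 | C=C(C)C1OC(C)(C)O[C@H]2CC(=O)[C@H](CC=C)[C@@]12C | intermediate
13 | isopropylmagnesium chloride | CC(C)[Mg]Cl | starting material
14 | tertiary carbinol (9α-OH, 9β-isopropyl), acetonide retained | C=C(C)C1OC(C)(C)O[C@H]2C[C@@](O)(C(C)C)[C@H](CC=C)[C@@]12C | intermediate
15 | monocyclic triol (C5 carbinol epimers, 7β-OH, 9α-OH, 9β-isopropyl, 10α-allyl) | C=C(C)C(O)[C@@]1(C)[C@@H](O)C[C@@](O)(C(C)C)[C@@H]1CC=C | intermediate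
16 | trans-fused bicyclic triol (C2=C3, C5 carbinol epimers) | C1C=C(C)C(O)[C@@]2(C)[C@@H](O)C[C@@](O)(C(C)C)[C@H]12 | intermediate
17 | enone diol (C5 ketone, C2=C3, 7β-OH, 9α-OH) | C1C=C(C)C(=O)[C@@]2(C)[C@@H](O)C[C@@](O)(C(C)C)[C@H]12 | intermediate
18 | 7,9-bis(triethylsilyl) ether of 17 | C1C=C(C)C(=O)[C@@]2(C)[C@@H](O[Si](CC)(CC)CC)C[C@@](O[Si](CC)(CC)CC)(C(C)C)[C@H]12 | intermediate
19 | potassium dienolate of 18 (C1=C2, C3=C5–O) | C1=CC(C)=C([O-])[C@@]2(C)[C@@H](O[Si](CC)(CC)CC)C[C@@](O[Si](CC)(CC)CC)(C(C)C)[C@H]12.[K+] | intermediate
20 | β,γ-unsaturated ketone (C1=C2), C3 epimers | C1=CC(C)C(=O)[C@@]2(C)[C@@H](O[Si](CC)(CC)CC)C[C@@](O[Si](CC)(CC)CC)(C(C)C)[C@H]12 | intermediate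
21 | 1β,2β-epoxy ketone | O1[C@H]2[C@@H]1C(C)C(=O)[C@@]3(C)[C@@H](O[Si](CC)(CC)CC)C[C@@](O[Si](CC)(CC)CC)(C(C)C)[C@H]23 | intermediate
22 | 1β-hydroxy enone (7,9-bis-silyl ether) | O[C@H]1C=C(C)C(=O)[C@@]2(C)[C@@H](O[Si](CC)(CC)CC)C[C@@](O[Si](CC)(CC)CC)(C(C)C)[C@H]12 | intermediate
23 | 4-methoxybenzoyl chloride | COc1ccc(cc1)C(Cl)=O | starting material
24 | 1β-anisoate of 22 | COc1ccc(C(=O)O[C@H]2C=C(C)C(=O)[C@@]3(C)[C@@H](O[Si](CC)(CC)CC)C[C@@](O[Si](CC)(CC)CC)(C(C)C)[C@H]23)cc1 | intermediate
25 | anisoate diol (7β-OH, 9α-OH) | COc1ccc(C(=O)O[C@H]2C=C(C)C(=O)[C@@]3(C)[C@@H](O)C[C@@](O)(C(C)C)[C@H]23)cc1 | intermediate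
26 | acetic anhydride | CC(=O)OC(C)=O | starting material
27 | 7β-acetate of 25 | COc1ccc(C(=O)O[C@H]2C=C(C)C(=O)[C@@]3(C)[C@@H](OC(C)=O)C[C@@](O)(C(C)C)[C@H]23)cc1 | intermediate
28 | saturated trans-hydrindanone (C3 epimers) | COc1ccc(C(=O)O[C@H]2CC(C)C(=O)[C@@]3(C)[C@@H](OC(C)=O)C[C@@](O)(C(C)C)[C@H]23)cc1 | intermediate
29 | trimethylsilyl enol ether (C3=C5) with 9-trimethylsilyl ether | COc1ccc(C(=O)O[C@H]2CC(C)=C(O[Si](C)(C)C)[C@@]3(C)[C@@H](OC(C)=O)C[C@@](O[Si](C)(C)C)(C(C)C)[C@H]23)cc1 | intermediate
30 | diiodomethane | ICI | starting material
31 | siloxycyclopropane (C4 bridging C3 and C5, drawn as the β-face adduct) | COc1ccc(C(=O)O[C@H]2C[C@@]4(C)C[C@@]4(O[Si](C)(C)C)[C@@]3(C)[C@@H](OC(C)=O)C[C@@](O[Si](C)(C)C)(C(C)C)[C@H]23)cc1 | intermediate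
32 | β-chloro ketone (C5 ketone, C3 chloride, seven-membered ring) | COc1ccc(C(=O)O[C@H]2CC(C)(Cl)CC(=O)[C@@]3(C)[C@@H](OC(C)=O)C[C@@](O[Si](C)(C)C)(C(C)C)[C@H]23)cc1 | intermediate
33 | ring-enlarged enone (C5 ketone, C3=C4, 9-trimethylsilyl ether) | COc1ccc(C(=O)O[C@H]2CC(C)=CC(=O)[C@@]3(C)[C@@H](OC(C)=O)C[C@@](O[Si](C)(C)C)(C(C)C)[C@H]23)cc1 | intermediate
34 | 5α-allylic alcohol, 9-trimethylsilyl ether | COc1ccc(C(=O)O[C@H]2CC(C)=C[C@H](O)[C@@]3(C)[C@@H](OC(C)=O)C[C@@](O[Si](C)(C)C)(C(C)C)[C@H]23)cc1 | intermediate
35 | target: 1β-(4-methoxybenzoyloxy)-7β-acetoxy-5α,9α-dihydroxy-9β-isopropyl-3,6α-dimethyl-10β-H-bicyclo[5.3.0]dec-3-ene | COc1ccc(C(=O)O[C@H]2CC(C)=C[C@H](O)[C@@]3(C)[C@@H](OC(C)=O)C[C@@](O)(C(C)C)[C@H]23)cc1 | target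

## Step count and least certain steps

Total step count: 22. Longest linear sequence: 22 steps (1 to 35); the route is fully linear, and 3, 5, 7, 13, 23, 26 and 30 are bought.

**Step 20 (key step).**
- What may go wrong: slow carbenoid addition to the hindered tetrasubstituted enol ether, with desilylation back to 28 by the zinc halide; cleavage of the external cyclopropane bond; loss of the C9 silyl ether followed by ionisation of the tertiary carbinol under FeCl3; and vinylogous elimination of the C1 anisoate from 33 if the base treatment is pushed.
- Fallback, from 28 back to 33: Sc(OTf)3-catalysed insertion of trimethylsilyldiazomethane, in which the less substituted α-carbon C3 migrates rather than quaternary C6, gives α-trimethylsilyl cycloheptanone F1. It loses silicon on acidic work-up to cycloheptanone F2 (C5 ketone, C4H2, C3H(CH3)). Me3SiOTf and Et3N give the C4=C5 silyl enol ether with 9-silyl ether F3, and Pd(OAc)2 in MeCN (Saegusa–Ito oxidation) then introduces the C3=C4 double bond and returns 33. The same two bonds to C4 are formed, but by a carbonyl homologation and a separate dehydrogenation.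

**Step 15 (with step 14).**
- What may go wrong: reconjugation of 20 before it is oxidised, and approach of the oxidant from the α face, which would erode the C1 configuration.

**Step 9.**
- What may go wrong: enolisation or β-hydride reduction instead of addition, and partial attack from the α face because the acetonide ring crowds the β face.
- Fallback, from 12 back to 16: aqueous AcOH removes the acetonide to give keto diol F4, and ring-closing metathesis gives bicyclic keto diol F5. Isopropenylmagnesium bromide with CeCl3 (an sp2 nucleophile without β-hydrogens) should add to the rigid trans-fused ketone from the β face, opposite the angular methyl, to give isopropenyl carbinol F6. H2 with RhCl(PPh3)3 then saturates only the 1,1-disubstituted alkene and returns 16.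

**Step 5.**
- What may go wrong: insufficient facial selectivity at C7, since the α face carries the C6 methyl and the allyl group, and retro-aldol cleavage of the β-hydroxy ketone under the basic hydride.
- Fallback, from 8 back to 9: reagent control in place of substrate control. Enantiopure chlorodiisopinocampheylborane (Ipc2BCl), which distinguishes the quaternary from the methylene flank of a ketone, is used in the enantiomeric form that delivers hydride to the α face. No new compound is formed.

**Step 21.**
- What may go wrong: poor facial selectivity on the flexible seven-membered enone, where the 7β-acetoxy group competes with the C6 methyl for control, and conjugate reduction.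
- Fallback, from 33 back to 34: reagent-controlled 1,2-reduction with an oxazaborolidine catalyst (Corey–Bakshi–Shibata reduction) and catecholborane, the catalyst enantiomer chosen for delivery to the β face. No new compound is formed.

## Further compounds

F1 | step 20 | α-trimethylsilyl cycloheptanone (silicon on C4) from 28 | COc1ccc(C(=O)O[C@H]2CC(C)C([Si](C)(C)C)C(=O)[C@@]3(C)[C@@H](OC(C)=O)C[C@@](O)(C(C)C)[C@H]23)cc1
F2 | step 20 | ring-enlarged saturated ketone (C5 ketone, C4H2, C3 methyl) | COc1ccc(C(=O)O[C@H]2CC(C)CC(=O)[C@@]3(C)[C@@H](OC(C)=O)C[C@@](O)(C(C)C)[C@H]23)cc1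
F3 | step 20 | C4=C5 trimethylsilyl enol ether with 9-trimethylsilyl ether | COc1ccc(C(=O)O[C@H]2CC(C)C=C(O[Si](C)(C)C)[C@@]3(C)[C@@H](OC(C)=O)C[C@@](O[Si](C)(C)C)(C(C)C)[C@H]23)cc1
F4 | step 9 | monocyclic keto diol (C9 ketone, C5 and C7 hydroxyls free) | C=C(C)C(O)[C@@]1(C)[C@@H](O)CC(=O)[C@@H]1CC=C
F5 | step 9 | bicyclic keto diol (C2=C3, C9 ketone) | C1C=C(C)C(O)[C@@]2(C)[C@@H](O)CC(=O)[C@H]12
F6 | step 9 | bicyclic 9β-isopropenyl 9α-carbinol | C1C=C(C)C(O)[C@@]2(C)[C@@H](O)C[C@@](O)(C(C)=C)[C@H]12
F0 | step 5 | none | none
F0 | step 21 | none | none
A1 | alternative 1 | bicyclo[5.3.0]decadiene bis(enol ether): C1 ethyl enol ether (C1=C10), C5 silyl enol ether (C4=C5), C7 silyl ether, C9 silyl ether with isopropyl, quaternary C6 methyl | CCOC1=C2[C@](O[Si](CC)(CC)CC)(C(C)C)C[C@H](O[Si](C)(C)C(C)(C)C)[C@]2(C)C(O[Si](C)(C)C(C)(C)C)=C[C@H](C)C1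
A2 | alternative 2 | methyl 5-(tert-butyldimethylsilyloxy)-5-isopropyl-2-methyl-3-oxo-2-(pivaloyloxymethyl)cyclopentane-1-carboxylate | O=C1C[C@@](O[Si](C)(C)C(C)(C)C)(C(C)C)[C@H](C(=O)OC)[C@@]1(C)COC(=O)C(C)(C)C
A3 | alternative 3 | 4-(tert-butyldimethylsilyloxy)-2-[(Z)-1-hydroxy-4-iodo-3-methylbut-3-enyl]-3-(4-methoxybenzyloxymethyl)-3-methylcyclopentan-1-one | O=C1C[C@H](O[Si](C)(C)C(C)(C)C)[C@](C)(COCc2ccc(OC)cc2)[C@H]1[C@@H](O)C/C(C)=C\I
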